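**Plan**
- Retrosynthetic cuts: C16–Cl; C13–C14 (Claisen) and C11=C12 (Z-selective olefination) of the chlorohydroxycyclopentenone; C8–CH3; ring A at C3–C4 together with the C4–C7 bond of a pinane cyclobutane; C10–C1 and C9–C11 back to (1R,5R)-verbenone.
- Forward order: the verbenone six-membered ring is ring B and its gem-dimethyl bridge is C4. Allyl groups are put on C10 (1,2-addition, anionic oxy-Cope) and C9 (enolate allylation). A strain-release fragmentation–cyclization then closes ring A. The C8 carbinol, the C11 aldehyde and the cyclopentanedione ring (olefination, Claisen) follow, and chlorination comes last.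
- Enabling feature: in the bicyclo[3.1.1]heptan-2-one, the cyclobutane bond C7–C4 lies α to the C8 carbonyl. Its heterolysis gives a ring-B enolate and a tertiary cation at C4, held on C5 next to the allyl group on C10.
- Stereochemistry: C5 is bought with verbenone. C10 is relayed by the bridge (anti addition, suprafacial [3,3] shift), which fixes the trans ring fusion in the key step. C9 is set by equilibration, C8 by equatorial methyl addition anti to the axial C10 methyl.
- The C11=C12 geometry comes from the Still–Gennari olefination and is carried through the Claisen closure; C16 is set by a catalyst-controlled chlorination.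

Key step: step 3

Remark: drimane numbering is used for the decalin (ring A = C1–C5, C10; ring B = C5–C10; C11 on C9; cyclopentenone C12–C16; β = face of the C10 methyl). The target is treated as the drawn enol tautomer, assumed configurationally stable at C16 in the absence of base.

**Step 1**
Reactants: 1 (1R,5R)-(+)-verbenone
Product: 2 2-allyl-4,6,6-trimethylbicyclo[3.1.1]hept-3-en-2-ol (allyl anti to the gem-dimethyl bridge)
Conditions: allylMgBr, THF, −78 to 0 °C; then H2O
Reagents that add atoms: allylmagnesium bromide, C=CC[Mg]Br
Why: Allyl Grignard reagents add 1,2 to enones, and attack on the C8 carbonyl should come from the face anti to the gem-dimethyl bridge, as hydride does in the reduction of verbenone to cis-verbenol (Grignard 1,2-addition).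

**Step 2**
Reactants: 2 allyl carbinol
Product: 5 3,4-diallyl-4,6,6-trimethylbicyclo[3.1.1]heptan-2-one (both allyl groups anti to the gem-dimethyl bridge), via potassium alkoxide 3 (not isolated), via potassium enolate 4 (not isolated)
Conditions: KH, 18-crown-6, THF, 0 °C to rt; then allyl bromide, −78 to 0 °C
Reagents that add atoms: allyl bromide, C=CCBr
Why: Anionic oxy-Cope rearrangement of the potassium 1,5-dien-3-olate should move the allyl group suprafacially from C8 to C10 on the face anti to the bridge, leaving the C10 methyl syn to the C4 bridge, and the regiodefined enolate is then C-allylated at C9 from the same open face (tandem oxy-Cope/enolate alkylation).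

**Step 3**
Reactants: 5 diallyl ketone
Product: 7 9α-allyl-2α-chloro-4,4,10β-trimethyl-trans-decalin-8-one, via carbocation titanium enolate 6 (not isolated)
Conditions: TiCl4 (2 equiv), CH2Cl2, −78 to −20 °C; then H2O
Reagents that add atoms: titanium tetrachloride, Cl[Ti](Cl)(Cl)Cl
Why: Proposed new method: TiCl4 binds the C8 carbonyl, and the cyclobutane bond C7–C4, which lies α to the carbonyl and overlaps with its π* orbital, should ionize with release of ring strain (raised further by the clash of the bridge methyl with the C10 methyl) to the titanium enolate and the 2-propyl cation at C4 (6); it is the only cyclobutane bond whose cleavage gives an enolate and a tertiary cation. The cation should be captured by the terminal carbon C3 of the C10 allyl group in a chair-like 6-endo-trig closure of ring A (the 5-exo mode would need a primary cation), and the developing C2 cation should collapse with chloride on the equatorial α side, since the β side is flanked by the axial C4 and C10 methyls; this 2α-chloride stereocenter is erased in step 5. The ring fusion comes out trans stereospecifically, because C4 on C5 and C1 on C10 were placed trans on ring B in step 2 and can be joined only from the diequatorial half-chair; C5 and C10 themselves are not touched. The closest known reaction types are the Lewis-acid cleavage of the cyclobutane of nopinone-type 2-oxopinanes to 4-(2-halo-2-propyl)cyclohexanone enolates and the Lewis-acid addition of tertiary alkyl chlorides to terminal alkenes, the carbocyclic counterpart of a halo-Prins closure. The step needs ring closure to outrun proton loss and hydride shift at the cation: proton loss and chloride capture at C4 are reversible under TiCl4 whereas the secondary C2 chloride is not re-ionized, the C9 allyl group is 1,3-trans to C4 and cannot reach it, and the aqueous quench protonates the enolate at C7.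

**Step 4**
Reactants: 7 9α-allyl chloro ketone
Product: 8 9β-allyl-2α-chloro-4,4,10β-trimethyl-trans-decalin-8-one
Conditions: NaOMe (cat.), MeOH, rt
Reagents that add atoms: none
Why: Equilibration through the C8/C9 enolate (ketone α-epimerization) should reprotonate C9 axially from the α face, anti to the axial C10 methyl, leaving the allyl group equatorial (9β); the equatorial C2 chloride has no anti-periplanar hydrogen for elimination.

**Step 5**
Reactants: 8 9β-allyl chloro ketone
Product: 9 9β-allyl-4,4,10β-trimethyl-trans-decalin-8-one
Conditions: Bu3SnH, AIBN (cat.), PhMe, 100 °C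
Reagents that add atoms: none
Why: Radical-chain hydrodechlorination removes the helper chloride and its stereocenter; the ketone and the terminal alkene are inert to the tin radical chain.

**Step 6**
Reactants: 9 decalone
Product: 10 9β-allyl-4,4,8α,10β-tetramethyl-trans-decalin-8β-ol
Conditions: MeMgBr, CeCl3, THF, −78 to 0 °C; then H2O
Reagents that add atoms: methylmagnesium bromide, C[Mg]Br
Why: Organocerium 1,2-addition to the hindered, enolizable ketone: the axial β trajectory is blocked by the 1,3-diaxial C10 methyl, so methyl should enter equatorially from the α side and give the axial 8β-alcohol with an 8α-methyl group.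

**Step 7**
Reactants: 10 allyl carbinol
Product: 11 4,4,8α,10β-tetramethyl-9β-[(E)-prop-1-enyl]-trans-decalin-8β-ol
Conditions: RuHCl(CO)(PPh3)3 (cat.), PhMe, 80 °C
Reagents that add atoms: none
Why: Ruthenium hydride catalyzed alkene isomerization (hydrometalation/β-hydride elimination) should move the terminal double bond into the more substituted (E)-prop-1-enyl position without affecting the tertiary alcohol.

**Step 8**
Reactants: 11 propenyl carbinol
Product: 12 8β-hydroxy-4,4,8α,10β-tetramethyl-trans-decalin-9β-carbaldehyde
Conditions: O3, CH2Cl2/MeOH, −78 °C; then Me2S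
Reagents that add atoms: ozone, [O-][O+]=O
Why: Ozonolysis with reductive work-up cleaves the only C=C bond to the C11 aldehyde with loss of acetaldehyde; no base is present, so C9 keeps its configuration and the β-hydroxy aldehyde is used directly.

**Step 9**
Reactants: 13 methyl bis(2,2,2-trifluoroethyl)phosphonoacetate; 14 chloroacetone
Product: 15 methyl 2-[bis(2,2,2-trifluoroethoxy)phosphoryl]-4-oxopentanoate (racemic)
Conditions: NaH, THF, 0 °C to rt
Reagents that add atoms: none
Why: C-alkylation of the sodium phosphonoacetate carbanion with the reactive α-chloro ketone (SN2) gives the α-acetonyl olefination reagent; its stereocenter is lost in step 10.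

**Step 10**
Reactants: 12 hydroxy aldehyde; 15 phosphonate
Product: 16 methyl (2Z)-2-{[8β-hydroxy-4,4,8α,10β-tetramethyl-trans-decalin-9β-yl]methylidene}-4-oxopentanoate
Conditions: KHMDS, 18-crown-6, THF, −78 °C
Reagents that add atoms: none
Why: Still–Gennari variant of the Horner–Wadsworth–Emmons reaction: with the trifluoroethyl phosphonate and a crown-separated potassium ion, addition is irreversible and elimination fast, so the kinetic alkene with the ester cis to C9 should form; the stabilized carbanion deprotonates neither the tertiary alcohol nor the α-branched aldehyde.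

**Step 11**
Reactants: 16 Z-keto ester
Product: 17 (4Z)-3-hydroxy-4-{[8β-hydroxy-4,4,8α,10β-tetramethyl-trans-decalin-9β-yl]methylidene}cyclopent-2-en-1-one (enol of the 4-alkylidenecyclopentane-1,3-dione)
Conditions: LiHMDS (2.5 equiv), THF, −78 to 0 °C; then cold 1 M HCl
Reagents that add atoms: none
Why: Intramolecular Claisen (Dieckmann-type) condensation of a γ-keto ester: the kinetic methyl-ketone enolate (C14) acylates C13 in a 5-exo-trig closure and the dione is removed as its enolate; with a lithium amide at low temperature the C11=C12 bond should not migrate, so the geometry from step 10 (C9 cis to C13) is carried over.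

**Step 12**
Reactants: 17 alkylidene dione
Product: 20 CNP0279879.2 (target), via tris-silyl fulvene 18 (not isolated), via silylated chloro enone 19 (not isolated)
Conditions: TMSOTf, Et3N, CH2Cl2, −78 to 0 °C; salts filtered off, solvent changed to PhMe; then NCS, chiral tert-leucine-derived arylpyrrolidine squaramide (10 mol %, enantiomer matched to 16R), −78 °C; then citric acid, MeOH, 0 °C
Reagents that add atoms: N-chlorosuccinimide, O=C1CCC(=O)N1Cl
Why: Proposed new method: exhaustive silylation should convert the vinylogous acid into the 1,3-bis(silyloxy)fulvene 18 (tertiary alcohol capped as well), whose largest HOMO coefficient lies at the ring terminus C16, so Cl+ from NCS bound to the hydrogen-bond-donor catalyst is delivered there and to one face only (catalyst control, because the decalin stereocenters are too remote to bias C16), the silyl group passes to succinimide, and mild methanolysis frees enol and alcohol without base, which would epimerize the new α-chloro ketone; the closest known reaction types are the squaramide-catalyzed enantioselective chlorination of silyl ketene acetals with NCS and the terminal halogenation of 1,3-bis(silyloxy)dienes.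

**Compound list**
1 | (1R,5R)-(+)-verbenone, commercial | CC1=CC(=O)[C@@H]2C[C@H]1C2(C)C | starting material
2 | 2-allyl-4,6,6-trimethylbicyclo[3.1.1]hept-3-en-2-ol, allyl anti and OH syn to the gem-dimethyl bridge | CC1=C[C@](O)(CC=C)[C@@H]2C[C@H]1C2(C)C | intermediate
3 | potassium alkoxide of 2 | CC1=C[C@]([O-])(CC=C)[C@@H]2C[C@H]1C2(C)C.[K+] | intermediate
4 | potassium 4-allyl-4,6,6-trimethylbicyclo[3.1.1]hept-2-en-2-olate, allyl anti to the bridge | C[C@@]1(CC=C)C=C([O-])[C@@H]2C[C@H]1C2(C)C.[K+] | intermediate
5 | 3,4-diallyl-4,6,6-trimethylbicyclo[3.1.1]heptan-2-one, both allyl groups anti to the bridge | C[C@@]1(CC=C)[C@H](CC=C)C(=O)[C@@H]2C[C@H]1C2(C)C | intermediate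
6 | ring-opened zwitterion: 2-propyl cation at C4 on C5, tetrachlorotitanate enolate at C7=C8 | C[C+](C)[C@@H]1CC=C(O[Ti-](Cl)(Cl)(Cl)Cl)[C@@H](CC=C)[C@@]1(C)CC=C | intermediate
7 | 9α-allyl-2α-chloro-4,4,10β-trimethyl-trans-decalin-8-one (5α-H) | CC1(C)C[C@H](Cl)C[C@]2(C)[C@H](CC=C)C(=O)CC[C@@H]12 | intermediate
8 | 9β-allyl-2α-chloro-4,4,10β-trimethyl-trans-decalin-8-one | CC1(C)C[C@H](Cl)C[C@]2(C)[C@@H](CC=C)C(=O)CC[C@@H]12 | intermediate
9 | 9β-allyl-4,4,10β-trimethyl-trans-decalin-8-one | CC1(C)CCC[C@]2(C)[C@@H](CC=C)C(=O)CC[C@@H]12 | intermediate
10 | 9β-allyl-4,4,8α,10β-tetramethyl-trans-decalin-8β-ol | CC1(C)CCC[C@]2(C)[C@@H](CC=C)[C@@](C)(O)CC[C@@H]12 | intermediate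
11 | 4,4,8α,10β-tetramethyl-9β-[(E)-prop-1-enyl]-trans-decalin-8β-ol | CC1(C)CCC[C@]2(C)[C@@H](/C=C/C)[C@@](C)(O)CC[C@@H]12 | intermediate
12 | 8β-hydroxy-4,4,8α,10β-tetramethyl-trans-decalin-9β-carbaldehyde | CC1(C)CCC[C@]2(C)[C@@H](C=O)[C@@](C)(O)CC[C@@H]12 | intermediate
13 | methyl bis(2,2,2-trifluoroethyl)phosphonoacetate, commercial | COC(=O)CP(=O)(OCC(F)(F)F)OCC(F)(F)F | starting material
14 | chloroacetone, commercial | CC(=O)CCl | starting material
15 | methyl 2-[bis(2,2,2-trifluoroethoxy)phosphoryl]-4-oxopentanoate, racemic | COC(=O)C(CC(C)=O)P(=O)(OCC(F)(F)F)OCC(F)(F)F | intermediate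
16 | methyl (2Z)-2-{[8β-hydroxy-4,4,8α,10β-tetramethyl-trans-decalin-9β-yl]methylidene}-4-oxopentanoate | CC1(C)CCC[C@]2(C)[C@@H](/C=C(\C(=O)OC)CC(C)=O)[C@@](C)(O)CC[C@@H]12 | intermediate
17 | (4Z)-3-hydroxy-4-{[8β-hydroxy-4,4,8α,10β-tetramethyl-trans-decalin-9β-yl]methylidene}cyclopent-2-en-1-one | CC1(C)CCC[C@]2(C)[C@@H](/C=C3\C(O)=CC(=O)C3)[C@@](C)(O)CC[C@@H]12 | intermediate
18 | tris(trimethylsilyl) derivative of 17: 1,3-bis(silyloxy)fulvene with C8 silyl ether | CC1(C)CCC[C@]2(C)[C@@H](/C=C3\C(O[Si](C)(C)C)=CC(O[Si](C)(C)C)=C3)[C@@](C)(O[Si](C)(C)C)CC[C@@H]12 | intermediate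
19 | (16R)-chloro enone with C13 silyl enol ether and C8 silyl ether | CC1(C)CCC[C@]2(C)[C@@H](/C=C3\C(O[Si](C)(C)C)=CC(=O)[C@@H]3Cl)[C@@](C)(O[Si](C)(C)C)CC[C@@H]12 | intermediate
20 | CNP0279879.2, (4E,5R)-5-chloro-3-hydroxy-4-{[(1R,2S,4aS,8aS)-2-hydroxy-2,5,5,8a-tetramethyldecahydronaphthalen-1-yl]methylidene}cyclopent-2-en-1-one | CC1(C)CCC[C@]2(C)[C@@H](/C=C3\C(O)=CC(=O)[C@@H]3Cl)[C@@](C)(O)CC[C@@H]12 | target

**Step count and risks**
Total step count: 12. Longest linear sequence: 11 (steps 1–8 and 10–12).

The three steps most likely to fail:

1. Step 3 (Proposed new method). The tertiary cation may be diverted before the alkene captures it: proton loss to an isopropenyl group, a 1,2-hydride shift from C5 that erodes the ring-fusion configuration, a carbonyl-ene closure on the activated ketone, or HCl addition to the allyl groups. Fallback with known chemistry, from 5 and back at 8: 5 would first be opened by the established acylative Lewis-acid cleavage of 2-oxopinane cyclobutanes (Ac2O, BF3·OEt2, Zn(OAc)2, CH2Cl2, rt) to the monocyclic 8-acetoxy-9α,10α-diallyl-5β-isopropenyl-10β-methylcyclohex-7-ene F1. In a separate operation the cation would be regenerated by Markovnikov protonation of the isopropenyl group and closed in a classical cation–olefin cyclization with chloride capture (HCl, SnCl4, CH2Cl2, −78 °C) to the 8-acetoxy-9α-allyl-2α-chloro-4,4,10β-trimethyl-trans-decal-7-ene F2. NaOMe/MeOH would then remove the acetate and equilibrate C9, arriving at 8.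

2. Step 12 (Proposed new method). Facial selectivity of chlorine transfer may be poor, chlorination may occur at C14 instead of C16, or the exocyclic alkene may isomerize in the fulvene. Fallback with known chemistry, from 17 and back at 20: 17 would be converted with LDA (3.3 equiv, THF, −78 °C) into the alkoxide/1,3-dicarbonyl dianion and chlorinated with NCS at the terminal carbanion carbon C16, the established regiochemistry of such dianions, without stereocontrol. 20 would be separated by preparative HPLC from the (16S)-epimer of the target F3, and F3 would be returned to the epimer mixture by deprotonation and reprotonation at C16 (LDA; then AcOH, −78 °C) for another pass.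

3. Step 10. Olefination of the hindered aldehyde may be slow, the Z-selectivity may erode on warming, and the β-hydroxy aldehyde may undergo retro-aldol cleavage or dehydration. Fallback, from 11 and back at 17: the tertiary alcohol of 11 would be acylated with bromoacetyl bromide/pyridine to the C8 bromoacetate F4, converted by an Arbuzov reaction with P(OEt)3 into the C8 diethylphosphonoacetate F5, and C-alkylated with chloroacetone (NaH, THF) to the C8 2-(diethoxyphosphoryl)-4-oxopentanoate F6. Ozonolysis (O3; Me2S) would give the C9 aldehyde phosphonate ester F7, and intramolecular Horner–Wadsworth–Emmons closure under Masamune–Roush conditions (LiCl, DBU, MeCN) would give the α-acetonyl α,β-unsaturated δ-lactone F8, in which the ring enforces C9 cis to C13. The conditions of step 11 (LiHMDS) applied to F8 would open the lactone by Claisen acylation and release the C8 alkoxide, arriving at 17.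

**Further compounds**
F1 | step 3 | 8-acetoxy-9α,10α-diallyl-5β-isopropenyl-10β-methylcyclohex-7-ene (ring-opened enol acetate) | C=C(C)[C@@H]1CC=C(OC(C)=O)[C@@H](CC=C)[C@@]1(C)CC=C
F2 | step 3 | 8-acetoxy-9α-allyl-2α-chloro-4,4,10β-trimethyl-trans-decal-7-ene | CC1(C)C[C@H](Cl)C[C@]2(C)[C@H](CC=C)C(OC(C)=O)=CC[C@@H]12
F3 | step 12 | (16S)-epimer of the target | CC1(C)CCC[C@]2(C)[C@@H](/C=C3\C(O)=CC(=O)[C@H]3Cl)[C@@](C)(O)CC[C@@H]12
F4 | step 10 | C8 bromoacetate of 11 | CC1(C)CCC[C@]2(C)[C@@H](/C=C/C)[C@@](C)(OC(=O)CBr)CC[C@@H]12
F5 | step 10 | C8 diethylphosphonoacetate of 11 | CC1(C)CCC[C@]2(C)[C@@H](/C=C/C)[C@@](C)(OC(=O)CP(=O)(OCC)OCC)CC[C@@H]12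
F6 | step 10 | C8 2-(diethoxyphosphoryl)-4-oxopentanoate of 11 | CC1(C)CCC[C@]2(C)[C@@H](/C=C/C)[C@@](C)(OC(=O)C(CC(C)=O)P(=O)(OCC)OCC)CC[C@@H]12
F7 | step 10 | C9 aldehyde bearing the C8 2-(diethoxyphosphoryl)-4-oxopentanoate | CC1(C)CCC[C@]2(C)[C@@H](C=O)[C@@](C)(OC(=O)C(CC(C)=O)P(=O)(OCC)OCC)CC[C@@H]12
F8 | step 10 | decalin-fused α-acetonyl α,β-unsaturated δ-lactone (O on C8, C11=C12 in the ring) | CC1(C)CCC[C@]2(C)[C@H]3C=C(CC(C)=O)C(=O)O[C@@]3(C)CC[C@@H]12
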